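The route rests on disconnecting the C6–C7 bond of ring B, the ring that carries the ester oxygen (C6) next to the isopropyl-bearing carbon (C7). A carbinol flanked by an isopropyl(enyl) group is the retron of an intramolecular carbonyl-ene reaction onto a prenyl-type alkene. In one flask, C5H5NH[CrO3Cl] should oxidise a primary alcohol on ring A to the C6 aldehyde, close ring B onto the isopropylidene terminus of the C10 side chain (setting C7, trans ring fusion), and oxidise the new carbinol to the C6 ketone. The precursor is a monocyclic cyclohexenylmethanol whose C5/C10 stereocentres come from an asymmetric Diels–Alder reaction and a [2,3]-Wittig shift.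

Key step: step 9

Remark on numbering: eudesmane numbering is used throughout (ring A = C1–C5, C10; ring B = C5–C10; C14 = methyl on C10; C15 = methyl on C4; β = the face of C14).

Remark on the chemistry: the tryptophan-derived oxazaborolidinone is assumed to shield the same enal face of methacrolein as it does for other 2-substituted acroleins; if the opposite sense were found, the catalyst from (R)-tryptophan would be used. Compounds 1, 3, 6, 19, 21 and all reagents are taken as purchasable.

Step 1
Reactants: 1 3-methylbut-3-en-2-one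
Product: 2 triisopropyl[(3-methylbuta-1,3-dien-2-yl)oxy]silane
Conditions: i-Pr3SiOTf, Et3N, CH2Cl2, 0 to 23 °C
Reagents that add atoms: triisopropylsilyl trifluoromethanesulfonate, CC(C)[Si](C(C)C)(C(C)C)OS(=O)(=O)C(F)(F)F
Why: Soft enolisation and O-silylation of the only enolisable position (the acetyl methyl group) should give the robust 2-silyloxy-1,3-diene (silyl dienol ether formation).

Step 2
Reactants: 2 triisopropyl[(3-methylbuta-1,3-dien-2-yl)oxy]silane; 3 methacrolein (2-methylprop-2-enal)
Product: 4 (S)-1,3-dimethyl-4-{[tri(propan-2-yl)silyl]oxy}cyclohex-3-ene-1-carbaldehyde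
Conditions: (S)-2-butyl-4-(1H-indol-3-ylmethyl)-3-(4-methylbenzenesulfonyl)-1,3,2-oxazaborolidin-5-one (10 mol %, from N-tosyl-(S)-tryptophan and n-BuB(OH)2), CH2Cl2, −78 °C
Reagents that add atoms: none
Why: Catalytic enantioselective Diels–Alder reaction in which the 2-silyloxy group sends the diene CH2 next to it onto the β-carbon of methacrolein ("para" adduct, closing ring A with oxygen at C3 and methyl at C4), the bulky silyl group suppresses the Mukaiyama aldol pathway, and the boron-bound enal stacked over the indole should be attacked on the Re face of its C2, setting the quaternary centre C10 as (S).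

Step 3
Reactants: 4 (S)-1,3-dimethyl-4-{[tri(propan-2-yl)silyl]oxy}cyclohex-3-ene-1-carbaldehyde
Product: 5 (S)-[(4-ethenyl-2,4-dimethylcyclohex-1-en-1-yl)oxy]tri(propan-2-yl)silane
Conditions: Ph3PCH3Br, KOt-Bu, THF, 0 to 23 °C
Reagents that add atoms: methyltriphenylphosphonium bromide, C[P+](c1ccccc1)(c1ccccc1)c1ccccc1.[Br-]
Why: Wittig methylenation of a non-enolisable aldehyde; the silyl enol ether is inert to the ylide and C10 is untouched.

Step 4
Reactants: 5 (S)-[(4-ethenyl-2,4-dimethylcyclohex-1-en-1-yl)oxy]tri(propan-2-yl)silane; 6 1-bromo-2-methylprop-1-ene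
Product: 8 (S)-{[2,4-dimethyl-4-(4-methylpent-3-en-1-yl)cyclohex-1-en-1-yl]oxy}tri(propan-2-yl)silane, via alkylborane 7 (not isolated)
Conditions: 9-BBN-H, THF, 23 °C; then 6, PdCl2(dppf) (5 mol %, dppf = 1,1'-bis(diphenylphosphino)ferrocene), aq. K3PO4, DMF, 50 °C
Reagents that add atoms: none
Why: 9-BBN should hydroborate only the monosubstituted vinyl group at its terminus (the tetrasubstituted enol ether is untouched), and B-alkyl Suzuki–Miyaura coupling with the vinylic bromide then installs the 4-methylpent-3-enyl chain (C9–C8–C7=C11).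

Step 5
Reactants: 8 (S)-{[2,4-dimethyl-4-(4-methylpent-3-en-1-yl)cyclohex-1-en-1-yl]oxy}tri(propan-2-yl)silane
Product: 9 (S)-2,4-dimethyl-4-(4-methylpent-3-en-1-yl)cyclohex-2-en-1-one
Conditions: Pd(OAc)2 (1.1 equiv), MeCN, 40 °C
Reagents that add atoms: none
Why: Saegusa–Ito oxidation: the regiodefined C3=C4 silyl enol ether gives a palladium enolate, and β-hydride elimination from C5 (favoured over the methyl group) should give the endocyclic 2-methyl enone regiospecifically.

Step 6
Reactants: 9 (S)-2,4-dimethyl-4-(4-methylpent-3-en-1-yl)cyclohex-2-en-1-one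
Product: 10 (1S,4S)-2,4-dimethyl-4-(4-methylpent-3-en-1-yl)cyclohex-2-en-1-ol
Conditions: (R)-1-methyl-3,3-diphenyltetrahydro-1H,3H-pyrrolo[1,2-c][1,3,2]oxazaborole (20 mol %), catecholborane, toluene, −78 °C
Reagents that add atoms: none
Why: Corey–Bakshi–Shibata reduction in which the α-methylvinyl arm acts as the large group, so the (R)-catalyst should give the (S)-carbinol at C3 under reagent control (hydroxyl cis to the C14 methyl), and any minor enantiomer of 9 becomes a separable diastereomer.

Step 7
Reactants: 10 (1S,4S)-2,4-dimethyl-4-(4-methylpent-3-en-1-yl)cyclohex-2-en-1-ol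
Product: 11 tributyl({[(1S,4S)-2,4-dimethyl-4-(4-methylpent-3-en-1-yl)cyclohex-2-en-1-yl]oxy}methyl)stannane
Conditions: KH, Bu3SnCH2I, 18-crown-6 (cat.), THF, 0 to 23 °C
Reagents that add atoms: tributyl(iodomethyl)stannane, CCCC[Sn](CCCC)(CCCC)CI
Why: Williamson etherification of the potassium alkoxide with a primary iodide; the carbinol centre is not touched.

Step 8
Reactants: 11 tributyl({[(1S,4S)-2,4-dimethyl-4-(4-methylpent-3-en-1-yl)cyclohex-2-en-1-yl]oxy}methyl)stannane
Product: 13 [(1R,6S)-2,6-dimethyl-6-(4-methylpent-3-en-1-yl)cyclohex-2-en-1-yl]methanol, via alkoxymethyllithium 12 (not isolated)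
Conditions: n-BuLi, THF, −78 to −20 °C
Reagents that add atoms: none
Why: Tin–lithium exchange followed by the Still–Wittig [2,3]-sigmatropic rearrangement, which is suprafacial, so the hydroxymethyl carbon (C6) should be delivered to C5 on the face that carried the oxygen (cis to C14, trans to the side chain, C5 = R) while the double bond moves to C3=C4.

Step 9
Reactants: 13 [(1R,6S)-2,6-dimethyl-6-(4-methylpent-3-en-1-yl)cyclohex-2-en-1-yl]methanol
Product: 16 (2S,4aR,8aR)-4a,8-dimethyl-2-(prop-1-en-2-yl)-3,4,4a,5,6,8a-hexahydronaphthalen-1(2H)-one, via aldehyde 14 (not isolated), via ene alcohol 15 (not isolated)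
Conditions: C5H5NH[CrO3Cl] (pyridinium chlorochromate, 3 equiv), CH2Cl2, 23 °C
Reagents that add atoms: none
Why: The chlorochromate first oxidises the primary alcohol to aldehyde 14; the acidic chromium reagent then activates the formyl group for a type 1 intramolecular carbonyl-ene (Prins-type) reaction in which C7 of the isopropylidene terminus bonds to C6 and an allylic methyl hydrogen passes to oxygen, and the resulting alcohol 15 is oxidised in the same flask to ketone 16; the closest known reaction type is the chlorochromate-mediated conversion of citronellol into isopulegone. Ring B closes in the 6-exo-trig sense through a chair transition state onto a ring A that already holds C6 and C9 trans and diequatorial, so the decalin should be trans-fused. The new stereocentre C7 is controlled by that chair, the developing isopropenyl group lying equatorial (7β), and because C7 is α to the new ketone any epimer would equilibrate to the same equatorial isomer. The carbinol configuration of 15 (expected 6α, since an axial C–O would be syn-axial to the C14 methyl) does not matter, because the second oxidation erases it. The step needs chemoselectivity for the side-chain alkene over the ring A alkene, secured because only C7 can reach C6 through a six-membered ring, and it needs closure to outrun acid-mediated migration of the C3=C4 bond into conjugation, which the fully substituted C10 tether should favour.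

Step 10
Reactants: 16 (2S,4aR,8aR)-4a,8-dimethyl-2-(prop-1-en-2-yl)-3,4,4a,5,6,8a-hexahydronaphthalen-1(2H)-one
Product: 17 (1R,2S,4aR,8aR)-4a,8-dimethyl-2-(prop-1-en-2-yl)-1,2,3,4,4a,5,6,8a-octahydronaphthalen-1-ol
Conditions: LiBH(s-Bu)3, THF, −78 °C; then H2O
Reagents that add atoms: none
Why: Reduction with a bulky trialkylborohydride: the β face of the C6 carbonyl is screened by the syn-axial C14 methyl, so hydride should enter from the α face (equatorial attack) and give the axial 6β-alcohol (C6 = R), as in the reduction of 6-oxo steroids.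

Step 11
Reactants: 17 (1R,2S,4aR,8aR)-4a,8-dimethyl-2-(prop-1-en-2-yl)-1,2,3,4,4a,5,6,8a-octahydronaphthalen-1-ol
Product: 18 (1R,2S,4aR,8aR)-4a,8-dimethyl-2-(propan-2-yl)-1,2,3,4,4a,5,6,8a-octahydronaphthalen-1-ol
Conditions: H2 (1 atm), RhCl(PPh3)3 (5 mol %), benzene, 23 °C
Reagents that add atoms: none
Why: Homogeneous hydrogenation with RhCl(PPh3)3 discriminates sterically, so the 1,1-disubstituted isopropenyl group should be reduced while the trisubstituted ring A alkene survives; no stereocentre is formed.

Step 12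
Reactants: 18 (1R,2S,4aR,8aR)-4a,8-dimethyl-2-(propan-2-yl)-1,2,3,4,4a,5,6,8a-octahydronaphthalen-1-ol; 19 2,2-dimethyl-1,3-dioxane-4,6-dione (Meldrum's acid)
Product: 20 3-{[(1R,2S,4aR,8aR)-4a,8-dimethyl-2-(propan-2-yl)-1,2,3,4,4a,5,6,8a-octahydronaphthalen-1-yl]oxy}-3-oxopropanoic acid
Conditions: toluene, 100 °C
Reagents that add atoms: none
Why: Thermal ring opening of Meldrum's acid by the alcohol (acylation through a highly reactive acyl ketene equivalent) tolerates hindered alcohols such as the axial 6β-hydroxyl and should give the malonic half-ester with loss of acetone, without touching C6.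

Step 13
Reactants: 20 3-{[(1R,2S,4aR,8aR)-4a,8-dimethyl-2-(propan-2-yl)-1,2,3,4,4a,5,6,8a-octahydronaphthalen-1-yl]oxy}-3-oxopropanoic acid; 21 4-hydroxybenzaldehyde
Product: 22 (1R,2S,4aR,8aR)-4a,8-dimethyl-2-(propan-2-yl)-1,2,3,4,4a,5,6,8a-octahydronaphthalen-1-yl (2E)-3-(4-hydroxyphenyl)prop-2-enoate
Conditions: pyridine, piperidine (cat.), 70 °C
Reagents that add atoms: none
Why: Knoevenagel–Doebner condensation: amine-catalysed condensation of the malonic half-ester with the aldehyde and decarboxylation should give the thermodynamically preferred (E)-cinnamate without phenol protection.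

Compound list
1 | 3-methylbut-3-en-2-one | CC(=O)C(C)=C | starting material
2 | triisopropyl[(3-methylbuta-1,3-dien-2-yl)oxy]silane | C=C(C)C(=C)O[Si](C(C)C)(C(C)C)C(C)C | intermediate
3 | methacrolein (2-methylprop-2-enal) | CC(=C)C=O | starting material
4 | (S)-1,3-dimethyl-4-{[tri(propan-2-yl)silyl]oxy}cyclohex-3-ene-1-carbaldehyde | CC1=C(O[Si](C(C)C)(C(C)C)C(C)C)CC[C@](C)(C=O)C1 | intermediate
5 | (S)-[(4-ethenyl-2,4-dimethylcyclohex-1-en-1-yl)oxy]tri(propan-2-yl)silane | CC1=C(O[Si](C(C)C)(C(C)C)C(C)C)CC[C@](C)(C=C)C1 | intermediate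
6 | 1-bromo-2-methylprop-1-ene | CC(C)=CBr | starting material
7 | 9-{2-[(1S)-1,3-dimethyl-4-{[tri(propan-2-yl)silyl]oxy}cyclohex-3-en-1-yl]ethyl}-9-borabicyclo[3.3.1]nonane | CC1=C(O[Si](C(C)C)(C(C)C)C(C)C)CC[C@](C)(CCB2C3CCCC2CCC3)C1 | intermediate
8 | (S)-{[2,4-dimethyl-4-(4-methylpent-3-en-1-yl)cyclohex-1-en-1-yl]oxy}tri(propan-2-yl)silane | CC1=C(O[Si](C(C)C)(C(C)C)C(C)C)CC[C@](C)(CCC=C(C)C)C1 | intermediate
9 | (S)-2,4-dimethyl-4-(4-methylpent-3-en-1-yl)cyclohex-2-en-1-one | CC1=C[C@@](C)(CCC=C(C)C)CCC1=O | intermediate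
10 | (1S,4S)-2,4-dimethyl-4-(4-methylpent-3-en-1-yl)cyclohex-2-en-1-ol | CC1=C[C@@](C)(CCC=C(C)C)CC[C@@H]1O | intermediate
11 | tributyl({[(1S,4S)-2,4-dimethyl-4-(4-methylpent-3-en-1-yl)cyclohex-2-en-1-yl]oxy}methyl)stannane | CC1=C[C@@](C)(CCC=C(C)C)CC[C@@H]1OC[Sn](CCCC)(CCCC)CCCC | intermediate
12 | ({[(1S,4S)-2,4-dimethyl-4-(4-methylpent-3-en-1-yl)cyclohex-2-en-1-yl]oxy}methyl)lithium | CC1=C[C@@](C)(CCC=C(C)C)CC[C@@H]1OC[Li] | intermediate
13 | [(1R,6S)-2,6-dimethyl-6-(4-methylpent-3-en-1-yl)cyclohex-2-en-1-yl]methanol | CC1=CCC[C@](C)(CCC=C(C)C)[C@H]1CO | intermediate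
14 | (1R,6S)-2,6-dimethyl-6-(4-methylpent-3-en-1-yl)cyclohex-2-ene-1-carbaldehyde | CC1=CCC[C@](C)(CCC=C(C)C)[C@H]1C=O | intermediate
15 | (1S,2S,4aR,8aR)-4a,8-dimethyl-2-(prop-1-en-2-yl)-1,2,3,4,4a,5,6,8a-octahydronaphthalen-1-ol | CC1=CCC[C@]2(C)CC[C@@H](C(C)=C)[C@H](O)[C@@H]12 | intermediate
16 | (2S,4aR,8aR)-4a,8-dimethyl-2-(prop-1-en-2-yl)-3,4,4a,5,6,8a-hexahydronaphthalen-1(2H)-one | CC1=CCC[C@]2(C)CC[C@@H](C(C)=C)C(=O)[C@@H]12 | intermediate
17 | (1R,2S,4aR,8aR)-4a,8-dimethyl-2-(prop-1-en-2-yl)-1,2,3,4,4a,5,6,8a-octahydronaphthalen-1-ol | CC1=CCC[C@]2(C)CC[C@@H](C(C)=C)[C@@H](O)[C@@H]12 | intermediate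
18 | (1R,2S,4aR,8aR)-4a,8-dimethyl-2-(propan-2-yl)-1,2,3,4,4a,5,6,8a-octahydronaphthalen-1-ol | CC1=CCC[C@]2(C)CC[C@@H](C(C)C)[C@@H](O)[C@@H]12 | intermediate
19 | 2,2-dimethyl-1,3-dioxane-4,6-dione (Meldrum's acid) | CC1(C)OC(=O)CC(=O)O1 | starting material
20 | 3-{[(1R,2S,4aR,8aR)-4a,8-dimethyl-2-(propan-2-yl)-1,2,3,4,4a,5,6,8a-octahydronaphthalen-1-yl]oxy}-3-oxopropanoic acid | CC1=CCC[C@]2(C)CC[C@@H](C(C)C)[C@@H](OC(=O)CC(=O)O)[C@@H]12 | intermediate
21 | 4-hydroxybenzaldehyde | O=Cc1ccc(O)cc1 | starting material
22 | (1R,2S,4aR,8aR)-4a,8-dimethyl-2-(propan-2-yl)-1,2,3,4,4a,5,6,8a-octahydronaphthalen-1-yl (2E)-3-(4-hydroxyphenyl)prop-2-enoate (CNP0220414.1) | CC1=CCC[C@]2(C)CC[C@@H](C(C)C)[C@@H](OC(=O)/C=C/c3ccc(O)cc3)[C@@H]12 | target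

Total step count: 13. Longest linear sequence: 13 steps (1 to 22).

Steps most likely to fail

Step 9. Acid-mediated migration of the C3=C4 double bond into conjugation with the aldehyde or the product ketone, epimerisation at C5, or over-oxidation may outrun the ene closure in the one-flask cascade. The fallback separates the three events and uses a proton-scavenging Lewis acid for the ring closure. It sets out from 13, which is oxidised with Dess–Martin periodinane (NaHCO3, CH2Cl2, 0 °C) to the isolated aldehyde 14. Aldehyde 14 is closed with Me2AlCl (CH2Cl2, −78 °C) in a Lewis-acid carbonyl-ene reaction to the alcohol 15. A second buffered Dess–Martin oxidation of 15 comes back to the route at 16. This fallback makes no compound outside the list (F0).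

Step 8. The lithiated ether may be consumed by [1,2]-shift or by protonation before the [2,3] shift reaches the neopentyl terminus C5. The fallback replaces the carbanion by a neutral carbene and sets out from 10. Heating 10 with N,N-dimethylformamide dimethyl acetal (xylene, 150 °C) should form the alkoxy(dimethylamino)carbene, whose suprafacial [2,3] shift gives (1R,6S)-N,N,2,6-tetramethyl-6-(4-methylpent-3-en-1-yl)cyclohex-2-ene-1-carboxamide F1. Partial reduction of F1 with Cp2Zr(H)Cl (THF, 23 °C) comes back to the route at 14, which is then treated with C5H5NH[CrO3Cl] as in step 9 (ene closure and one oxidation) to reach 16.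

Step 5. Transfer of the hindered triisopropylsilyl enol ether to divalent palladium may be slow, or β-hydride loss may turn toward the methyl group. The fallback replaces the palladium enolate by a halogenation and elimination pair and sets out from 8. Bromination with N-bromosuccinimide (THF, −78 °C) should give (4S)-2-bromo-2,4-dimethyl-4-(4-methylpent-3-en-1-yl)cyclohexan-1-one F2 as a mixture of C2 epimers. Dehydrobromination of F2 under equilibrating conditions (LiBr, Li2CO3, DMF, 120 °C) comes back to the route at 9.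

Further compounds
F0 | step 9 | none | none
F1 | step 8 | (1R,6S)-N,N,2,6-tetramethyl-6-(4-methylpent-3-en-1-yl)cyclohex-2-ene-1-carboxamide | CC1=CCC[C@](C)(CCC=C(C)C)[C@H]1C(=O)N(C)C
F2 | step 5 | (4S)-2-bromo-2,4-dimethyl-4-(4-methylpent-3-en-1-yl)cyclohexan-1-one | CC1(Br)C[C@@](C)(CCC=C(C)C)CCC1=O
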